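## Analysis of the target

Target 30 is a labdane whose rings A and B form a trans-fused decalin; ring B holds a tetrasubstituted C8–C9 alkene that carries the C17 methyl group on C8 and the six-carbon (E)-3-methylpent-2-enoic acid unit (C11–C16) on C9. There are five stereocentres, of configuration 3R,4S,5R,6R,10S: quaternary C10 (β-methyl C20), C5 (α-H), quaternary C4 (α-methyl C18, β-CH2O-isovalerate C19), C3 (α-isovalerate, axial) and C6 (β-hydroxyl, axial). C19, C20 and the 6-hydroxyl are mutually 1,3-diaxial on the β-face, and the C3 ester is axial on the α-face. The sensitive groups are the two isovalerates (base-labile and next to a free hydroxyl), the hindered 6β-hydroxyl that must stay unacylated, the tetrasubstituted alkene (it migrates under acid) and the (E)-enoic acid. The difficulty lies in the contiguous C3–C6 array, in which C5 sits between two quaternary carbons, in telling three oxygen functions apart, and in the tetrasubstituted alkene. The route rests on one feature: once the chain is cut at C12–C13, C8=C9 with C17 on C8 and a vinyl group (C11=C12) on C9 is a 1-vinyl-2-methylcyclohexene. That is the product pattern of an enyne ring closure between an ethynyl group on C10 and a 2-methylallyl group on C6, so ring B can be closed last on a finished ring A.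

## Retrosynthetic reasoning

**30 ⇒ 29.** The acid is unmasked last from a 2-(trimethylsilyl)ethyl ester. Fluoride spares the two isovalerates, and acid, which would move the C8–C9 alkene, is avoided.

**29 ⇒ 23 + 27.** The C12–C13 bond is cut. Hydroboration of the vinyl group of 23 (giving borane 28) and sp3–sp2 cross-coupling with enol triflate 27 brings in C13–C16 with the alkene geometry already fixed in a small fragment. An olefination at C13=C14 would leave that geometry open. Triflate 27 comes from acetoacetate 26, which comes from 24 and 25.

**23 ⇒ 22 (key).** The C8–C9 ring bond and the C11–C12 bond are cut together. Going forward, the alkyne on C10 and the isopropenyl terminus on the C6 side chain of 22 are joined by a ruthenium carbene, which closes ring B and moves the alkene methylene to the alkyne terminus. All five stereocentres and both esters are already in place, and the geometry of the tetrasubstituted alkene is fixed by the ring.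

**22 ⇒ 18 + 19.** The C6–C7 bond is cut next to the carbinol. A reagent-controlled methallylboration of aldehyde 18 (through 20 and 21) sets C6, and the boron reagent leaves the two esters alone.

**18 ⇒ 16 ⇒ 15 ⇒ 13 + 14.** The C6 aldehyde is traced to a tert-butyl ester. This is the one carbonyl group that survives the hydride reduction of C19 and is then released by acid after O3 and O19 have each been acylated with one equivalent of 14. The 6-hydroxyl therefore does not exist while the other two oxygens are esterified, and no hydroxyl has to be told from another.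

**13 ⇒ 12 ⇒ 11.** The C19 alcohol comes from the methyl ester, and the C3 carbinol from the ketone by a reagent-controlled reduction, because the monocyclic ring gives no dependable facial bias.

**11 ⇒ 10 ⇒ 9.** The C4–C18 bond is cut (alkylation of a β-keto ester enolate anti to the C5 substituent), then the C9–C11 bond (one-carbon homologation of the C10 aldehyde to the alkyne).

**9 ⇒ 5 + 7 (through 8).** The C4–C5 and C1–C10 bonds of ring A are cut in a Diels–Alder sense. Diene 5 supplies C1–C4 with the C3 oxygen and the C19 carboxyl. Dienophile 7 supplies C5 and C10 with the methyl group, the formyl group (later the alkyne) and the tert-butyl ester (later C6); its (E)-geometry becomes the trans relation of C9 and C6.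

**5 ⇒ 4 ⇒ 3 ⇒ 1 + 2, and 7 ⇒ 6.** These are an aldol/oxidation/silylation sequence and an allylic oxidation.

## Alternatives that were turned down

Alternative 1: Here C3–C4 and C5–C10 are cut in an intramolecular Diels–Alder reaction. Heating a substrate in which a 1-silyloxy diene (C3, C2, C1, C10) is tethered through C6–C9 to the alkene of a butenolide would give tricyclic lactone A1, with both rings closed and C3, C4, C5 and C10 set relative to C6 in one step.
- For it: the step count of the skeleton is low, and the 19,6β-lactone separates O19/O6 from O3 at no cost. On that point it is stronger than the chosen route, which spends five steps on oxygen differentiation.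
- Against it: both new bonds join a carbon that becomes quaternary (C4, C10). The diene terminus C10 is fully substituted, so one group must point inward in the reactive s-cis form. The configuration at C3 depends on an endo/exo preference that the tether may not enforce. The acyclic substrate must already contain the stereodefined tetrasubstituted C8=C9 alkene, for which there is no easy method.
- After the cycloaddition, the C1=C2 alkene must be reduced selectively, the lactone reduced, the C3 silyl ether exchanged, and the C13 ketone olefinated with an E/Z problem.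
- The chosen route gives up that one-step build-up and gains a ring closure in which the tetrasubstituted alkene cannot have the wrong geometry or position.

Alternative 2: Here C4–C5 and C1–C10 are cut with ring B already present as the quinone monoketal A2 (taken as the dimethyl ketal). BINOL–TiCl2, from BINOL and TiCl2(O-i-Pr)2, would activate the C9 carbonyl, and a silyloxy dienoate of the type of 5 would add across C5=C10. Acid work-up would free the C3 and C6 ketones and give trione A3.
- For it: it is convergent, starts from a cheap symmetric dienone, and reaches a decalin with C10 set in one catalytic step. It is shorter to the bicycle than the chosen route.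
- Against it: the dienophile is a methyl-substituted alkene of a cross-conjugated dienone, hence sluggish. The catalyst must choose between two enantiotopic alkene faces of a non-chelating substrate. A3 then needs much redox editing: three ketones must be told apart, C9 must be turned from a ketone into an alkene carbon bearing the side chain, the C7=C8 enone must be moved to C8=C9, C6 must become the axial alcohol, and C4 still has to be methylated.
- The chosen route is longer before ring B exists but needs no such editing of ring B afterwards.

Alternative 3: Here C4–C5 and C9–C10 are cut in an oxidative radical bicyclisation. Mn(OAc)3 would oxidise the β-keto ester terminus of an acyclic diene to the C4 radical, two 6-endo additions would close rings A and B, and Cu(OAc)2 would turn the C8 radical into the exocyclic alkene of A4.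
- For it: it forms the most skeletal bonds per step of all four plans, and the axial C4 ester and the trans ring fusion are the usual outcome of this reaction type.
- Against it: absolute control must come from the C6 silyloxy group alone, and A4 carries it in the 6α-configuration, so C6 has to be inverted by oxidation and reduction. The 8(17)-alkene must then be isomerised into the tetrasubstituted position, where the 7-ene competes. C3 still needs reduction to the axial alcohol. The E,E-configured acyclic substrate and the later C13 olefination add steps.
- The chosen route forms the C8=C9 alkene directly where it is needed and sets C6 with a reagent.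

Key step: step 14

Remark on locants: ring A compounds carry the labdane locants of the target (ring carbons C1–C5 and C10; substituent carbons C6, C9, C11, C18, C19, C20); β is the face of the C20 methyl group.

Assumption: in step 5 the (R)-prolinol-derived oxazaborolidinium ion is taken to leave open the face of 7 that is Si at both alkene carbons (formyl C–H···O binding model for 2-substituted enals); if the sense is the reverse, the mirror-image catalyst is meant.

## Route

Step 1
Reactants: 1 methyl acetate; 2 acrolein
Product: 3 methyl 3-hydroxypent-4-enoate (racemic)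
Conditions: LDA, THF, −78 °C; then 2, −78 °C; aq. NH4Cl
Reagents that add atoms: none
Why: Crossed aldol addition; the lithium ester enolate adds 1,2 to the enal at low temperature. The carbinol is oxidised in the next step, so no stereocontrol is needed.

Step 2
Reactants: 3 methyl 3-hydroxypent-4-enoate
Product: 4 methyl 3-oxopent-4-enoate
Conditions: Dess–Martin periodinane, CH2Cl2, 0 °C → rt; used at once
Reagents that add atoms: none
Why: Dess–Martin oxidation of the allylic alcohol gives the vinyl ketone (a Nazarov-type β-keto ester) under neutral conditions that spare this polymerisation-prone enone.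

Step 3
Reactants: 4 methyl 3-oxopent-4-enoate
Product: 5 methyl (2Z)-3-[(triisopropylsilyl)oxy]penta-2,4-dienoate
Conditions: i-Pr3SiOTf, Et3N, CH2Cl2, −78 → 0 °C
Reagents that add atoms: triisopropylsilyl trifluoromethanesulfonate, CC(C)[Si](C(C)C)(C(C)C)OS(=O)(=O)C(F)(F)F
Why: Soft enolisation and O-silylation of the β-keto ester give the 2-silyloxy diene. The (Z)-enol ether (ester and silyloxy cis) follows from the internally bonded enol and leaves only hydrogen inside the s-cis diene.

Step 4
Reactants: 6 tert-butyl 3-methylbut-2-enoate
Product: 7 tert-butyl (2E)-3-methyl-4-oxobut-2-enoate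
Conditions: SeO2, 1,4-dioxane, reflux
Reagents that add atoms: selenium dioxide, O=[Se]=O
Why: Riley allylic oxidation takes the methyl group trans to the ester to the aldehyde and gives the (E)-enal, as with the lower alkyl esters.

Step 5
Reactants: 5 methyl (2Z)-3-[(triisopropylsilyl)oxy]penta-2,4-dienoate; 7 tert-butyl (2E)-3-methyl-4-oxobut-2-enoate
Product: 9 ring A keto aldehyde [C3 ketone; C4 CO2Me (epimers/enol); C5β CO2t-Bu; C10β CH3; C10α CHO], via cycloadduct silyl enol ether 8 (not isolated)
Conditions: (R)-3,3-diphenyl-1-(o-tolyl)tetrahydro-1H,3H-pyrrolo[1,2-c][1,3,2]oxazaborole·HN(SO2CF3)2 (20 mol %), CH2Cl2, −78 → −40 °C; then HF·pyridine, THF, 0 °C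
Reagents that add atoms: none
Why: Catalytic asymmetric Diels–Alder reaction with the chiral oxazaborolidinium ion bound to the aldehyde; the nucleophilic ester-bearing diene terminus bonds to the carbon β to the formyl group (C4–C5) and the CH2 terminus to the methyl-bearing carbon (C1–C10). The (E)-geometry of 7 becomes the trans relation of the C10 formyl and C5 ester groups, and the open face of the bound enal sets C5 and C10 together. C4 is enolisable and is left undefined; fluoride then frees the C3 ketone.

Step 6
Reactants: 9 ring A keto aldehyde
Product: 10 alkynyl keto ester [as 9 with C10α ethynyl in place of formyl]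
Conditions: dimethyl (1-diazo-2-oxopropyl)phosphonate, K2CO3, MeOH, 0 °C → rt
Reagents that add atoms: dimethyl (1-diazo-2-oxopropyl)phosphonate, CC(=O)C(=[N+]=[N-])P(=O)(OC)OC
Why: Seyferth–Gilbert homologation with the Ohira–Bestmann reagent; the non-enolisable aldehyde gives an alkylidene carbene whose 1,2-hydrogen shift gives the terminal alkyne. The β-keto ester is protected as its potassium enolate, and carbonate does not epimerise the ester-bearing C5.

Step 7
Reactants: 10 alkynyl keto ester
Product: 11 methylated keto ester [C3 ketone; C4α CH3; C4β CO2Me; C5β CO2t-Bu; C10β CH3; C10α ethynyl]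
Conditions: MeI, K2CO3, acetone, rt → 40 °C
Reagents that add atoms: iodomethane, CI
Why: C-Alkylation of the β-keto ester enolate; iodomethane enters from the α-face, anti to the adjacent C5 tert-butoxycarbonyl group, which allylic strain with the enolate ester holds pseudo-axial on the β-face, and this gives the 4α-methyl, 4β-ester arrangement. Placing this step after step 6 keeps the then non-enolisable β-keto ester away from methoxide (retro-Claisen cleavage).

Step 8
Reactants: 11 methylated keto ester
Product: 12 3α-alcohol [as 11 with C3α OH]
Conditions: (S)-1-methyl-3,3-diphenyltetrahydro-1H,3H-pyrrolo[1,2-c][1,3,2]oxazaborole (0.5 equiv), catecholborane, toluene, −78 → −40 °C; then MeOH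
Reagents that add atoms: none
Why: Corey–Bakshi–Shibata reduction; the ketone binds with quaternary C4 as the large and C2 as the small flank, so the (S)-catalyst delivers hydride to the β-face and gives the (3R) (3α) carbinol under reagent control. Catecholborane is used because it does not hydroborate the alkyne at this temperature.

Step 9
Reactants: 12 3α-alcohol
Product: 13 3α,19-diol [C4β CH2OH; C5β CO2t-Bu retained]
Conditions: LiBH4, THF, 0 °C → rt; aq. NH4Cl
Reagents that add atoms: none
Why: Chemoselective ester reduction; LiBH4 reduces the methyl ester and leaves the alkyne and the tert-butyl ester, which is shielded by the tert-butyl group and by its two quaternary neighbours. The temperature is kept at or below rt so that the new alkoxide does not attack the tert-butyl ester.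

Step 10
Reactants: 13 3α,19-diol; 14 isovaleryl chloride (3-methylbutanoyl chloride)
Product: 15 3α,19-diisovalerate tert-butyl ester
Conditions: 14 (3 equiv in all), pyridine, 4-(dimethylamino)pyridine (cat.), CH2Cl2, 0 °C → rt
Reagents that add atoms: isovaleryl chloride (compound 14, second equivalent), CC(C)CC(Cl)=O
Why: Acyl-transfer-catalysed esterification of both hydroxyls, each of which takes up one molecule of the acid chloride, so at least two equivalents are needed and an excess is used. No other hydroxyl is present, so no selectivity is needed.

Step 11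
Reactants: 15 3α,19-diisovalerate tert-butyl ester
Product: 16 C6 carboxylic acid
Conditions: CF3CO2H, CH2Cl2, 0 °C → rt
Reagents that add atoms: none
Why: Acidolysis of the tert-butyl ester through the tert-butyl cation; it does not depend on access to the hindered carbonyl, and the isovalerates and the alkyne are inert.

Step 12
Reactants: 16 C6 carboxylic acid
Product: 18 C6 aldehyde [C5β CHO; 3α,19-diisovalerate; C10α ethynyl], via acid chloride 17 (not isolated)
Conditions: (COCl)2, DMF (cat.), CH2Cl2, 0 °C; evaporate; then LiAlH(O-t-Bu)3, THF, −78 °C
Reagents that add atoms: oxalyl chloride, O=C(Cl)C(Cl)=O (chlorine of 17 only)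
Why: Acid chloride formation followed by reduction with the single hydride of LiAlH(O-t-Bu)3, which stops at the aldehyde and does not reduce alkyl esters at −78 °C. The acid chloride is used at once so that the neighbouring C19 ester cannot transfer its acyl group.

Step 13
Reactants: 18 C6 aldehyde; 19 3-chloro-2-methylprop-1-ene
Product: 22 ring A enyne (3R,4S,5R,6R,10S) [3α,19-diisovalerate; C6 carbinol bearing the 2-methylallyl group; C10α ethynyl], via methallylmagnesium chloride 20 (not isolated), via B-methallyldiisopinocampheylborane 21 (not isolated)
Conditions: 19, Mg, THF; (+)-B-methoxydiisopinocampheylborane [from (−)-α-pinene], Et2O, −78 °C → rt; then 18, Et2O, −78 °C; then H2O2, pH 7 buffer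
Reagents that add atoms: (+)-B-methoxydiisopinocampheylborane, COB([C@H]1C[C@H]2C[C@@H]([C@@H]1C)C2(C)C)[C@H]1C[C@H]2C[C@@H]([C@@H]1C)C2(C)C (boron and isopinocampheyl groups of 21 only); magnesium, [Mg] (in 20 only)
Why: Brown asymmetric methallylboration through a chair (Zimmerman–Traxler) transition state; this antipode of the reagent adds to the Re face of the aldehyde and gives the (6R) carbinol, which becomes the 6β-hydroxyl. Allylboranes do not attack alkyl esters or the alkyne.

Step 14
Reactants: 22 ring A enyne
Product: 23 3α,19-bis(3-methylbutanoyloxy)-13,14,15,16-tetranorlabda-8,11-dien-6β-ol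
Conditions: second-generation Grubbs catalyst RuCl2(=CHPh)(PCy3)(H2IMes) (2 × 5 mol %), ethylene (1 atm), toluene (0.005 M), 80 °C; then argon purge, 80 °C
Reagents that add atoms: none
Why: Ring-closing enyne metathesis: Ru=CH2, formed from the catalyst and ethylene, adds to the terminal alkyne to give the vinyl carbene at C9, which undergoes [2+2] cycloaddition and cycloreversion with the isopropenyl group, forming C8=C9 and returning the expelled methylene to the alkyne terminus as C12. The closest known reaction type is the ethylene-promoted closure of 1,7-enynes to 1-vinylcyclohexenes, including closures onto 1,1-disubstituted alkenes with N-heterocyclic-carbene ruthenium catalysts. Ring B closes in the exo mode as a six-membered ring. No stereocentre is formed, and the five present lie outside the reacting atoms. The step needs exo closure in preference to the seven-membered endo diene and to plain cross-metathesis with ethylene (an acyclic 2-substituted butadiene). The chair of ring A with the C10 ethynyl and C5 side chain trans-diequatorial holds the two termini within reach, and the quaternary C10 helps closure. The cross-metathesis triene still carries metathesis-active alkenes and can re-enter the catalytic cycle, whereas the tetrasubstituted, conjugated ring alkene of 23 is inert to the catalyst and should accumulate. The argon purge at the end allows any such triene to close.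

Step 15
Reactants: 24 2,2,6-trimethyl-4H-1,3-dioxin-4-one; 25 2-(trimethylsilyl)ethanol
Product: 26 2-(trimethylsilyl)ethyl 3-oxobutanoate
Conditions: xylene, 140 °C
Reagents that add atoms: none
Why: Thermal retro-[4+2] of the dioxinone releases acetylketene, which the alcohol traps (acetoacetylation).

Step 16
Reactants: 26 2-(trimethylsilyl)ethyl 3-oxobutanoate
Product: 27 2-(trimethylsilyl)ethyl (2E)-3-{[(trifluoromethyl)sulfonyl]oxy}but-2-enoate
Conditions: (CF3SO2)2O, aq. Me4NOH, hexanes, 5 °C → rt
Reagents that add atoms: trifluoromethanesulfonic anhydride, O=S(=O)(OS(=O)(=O)C(F)(F)F)C(F)(F)F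
Why: O-Sulfonylation of the acetoacetate enolate under two-phase Schotten–Baumann conditions; the non-chelating tetramethylammonium counter-ion favours the extended enolate and so the (E)-enol triflate (triflate trans to the ester), whereas a lithium base gives the (Z)-isomer. The (E)-electrophile is made this way because hydroiodination of the corresponding ynoate gives the (Z)-iodide.

Step 17
Reactants: 23 tetranorlabdadienol; 27 (E)-enol triflate
Product: 29 2-(trimethylsilyl)ethyl (13E)-6β-hydroxy-3α,19-bis(3-methylbutanoyloxy)labda-8,13-dien-15-oate, via C12 alkyl-9-BBN borane 28 (not isolated)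
Conditions: 9-BBN (2.5 equiv), THF, 0 °C → rt; then 27, PdCl2(dppf) (10 mol %; dppf = 1,1'-bis(diphenylphosphino)ferrocene), aq. K3PO4, DMF, rt → 50 °C
Reagents that add atoms: 9-borabicyclo[3.3.1]nonane, B1C2CCCC1CCC2 (boron unit of 28 only)
Why: 9-BBN hydroborates only the monosubstituted C11=C12 alkene, with boron at C12, and the excess covers the free hydroxyl. B-alkyl Suzuki–Miyaura coupling with the enol triflate forms C12–C13 with retention of the alkene geometry, which gives the (13E)-enoate.

Step 18
Reactants: 29 silylethyl ester
Product: 30 (13E)-6β-hydroxy-3α,19-bis(3-methylbutanoyloxy)labda-8,13-dien-15-oic acid (CNP0333611.1)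
Conditions: Bu4NF, THF, 0 °C → rt; then cold 0.5 M HCl
Reagents that add atoms: none
Why: Fluoride attacks silicon and the 2-(trimethylsilyl)ethyl ester fragments to the carboxylate, ethene and the fluorosilane. The hindered isovalerates are slow to react under these conditions, and an acyl shift from the primary O19 to the crowded axial O6 is thermodynamically unfavourable.

## Compound list

1 | methyl acetate | CC(=O)OC | starting material
2 | acrolein (prop-2-enal) | C=CC=O | starting material
3 | methyl 3-hydroxypent-4-enoate (racemic) | COC(=O)CC(O)C=C | intermediate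
4 | methyl 3-oxopent-4-enoate | COC(=O)CC(=O)C=C | intermediate
5 | methyl (2Z)-3-[(triisopropylsilyl)oxy]penta-2,4-dienoate | COC(=O)/C=C(\O[Si](C(C)C)(C(C)C)C(C)C)C=C | intermediate
6 | tert-butyl 3-methylbut-2-enoate | CC(C)=CC(=O)OC(C)(C)C | starting material
7 | tert-butyl (2E)-3-methyl-4-oxobut-2-enoate | O=C/C(C)=C/C(=O)OC(C)(C)C | intermediate
8 | cycloadduct silyl enol ether: cyclohex-2-ene (C2=C3) with 3-OSi(i-Pr)3, C4 CO2Me (configuration open), C5β CO2t-Bu, C10β CH3, C10α CHO | O=C[C@@]1(C)CC=C(O[Si](C(C)C)(C(C)C)C(C)C)C(C(=O)OC)[C@@H]1C(=O)OC(C)(C)C | intermediate (not isolated)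
9 | ring A keto aldehyde: C3 ketone, C4 CO2Me (epimers/enol), C5β CO2t-Bu, C10β CH3, C10α CHO | O=C[C@@]1(C)CCC(=O)C(C(=O)OC)[C@@H]1C(=O)OC(C)(C)C | intermediate
10 | alkynyl keto ester: as 9 with C10α ethynyl | C#C[C@@]1(C)CCC(=O)C(C(=O)OC)[C@@H]1C(=O)OC(C)(C)C | intermediate
11 | methylated keto ester: C3 ketone, C4α CH3, C4β CO2Me, C5β CO2t-Bu, C10β CH3, C10α ethynyl | C#C[C@@]1(C)CCC(=O)[C@](C)(C(=O)OC)[C@@H]1C(=O)OC(C)(C)C | intermediate
12 | 3α-alcohol: as 11 with C3α OH | C#C[C@@]1(C)CC[C@@H](O)[C@](C)(C(=O)OC)[C@@H]1C(=O)OC(C)(C)C | intermediate
13 | 3α,19-diol: C3α OH, C4β CH2OH, C4α CH3, C5β CO2t-Bu, C10β CH3, C10α ethynyl | C#C[C@@]1(C)CC[C@@H](O)[C@](C)(CO)[C@@H]1C(=O)OC(C)(C)C | intermediate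
14 | isovaleryl chloride (3-methylbutanoyl chloride) | CC(C)CC(Cl)=O | starting material
15 | 3α,19-diisovalerate tert-butyl ester | C#C[C@@]1(C)CC[C@@H](OC(=O)CC(C)C)[C@](C)(COC(=O)CC(C)C)[C@@H]1C(=O)OC(C)(C)C | intermediate
16 | C6 carboxylic acid (3α,19-diisovalerate) | C#C[C@@]1(C)CC[C@@H](OC(=O)CC(C)C)[C@](C)(COC(=O)CC(C)C)[C@@H]1C(=O)O | intermediate
17 | C6 acid chloride | C#C[C@@]1(C)CC[C@@H](OC(=O)CC(C)C)[C@](C)(COC(=O)CC(C)C)[C@@H]1C(Cl)=O | intermediate (not isolated)
18 | C6 aldehyde (3α,19-diisovalerate, C10α ethynyl) | C#C[C@@]1(C)CC[C@@H](OC(=O)CC(C)C)[C@](C)(COC(=O)CC(C)C)[C@@H]1C=O | intermediate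
19 | 3-chloro-2-methylprop-1-ene | C=C(C)CCl | starting material
20 | methallylmagnesium chloride | C=C(C)C[Mg]Cl | intermediate (not isolated)
21 | B-methallyldiisopinocampheylborane, (+)-series | C=C(C)CB([C@H]1C[C@H]2C[C@@H]([C@@H]1C)C2(C)C)[C@H]1C[C@H]2C[C@@H]([C@@H]1C)C2(C)C | intermediate (not isolated)
22 | ring A enyne (3R,4S,5R,6R,10S): 3α,19-diisovalerate, (6R)-carbinol with 2-methylallyl group, C10α ethynyl | C#C[C@@]1(C)CC[C@@H](OC(=O)CC(C)C)[C@](C)(COC(=O)CC(C)C)[C@@H]1[C@H](O)CC(C)=C | intermediate
23 | 3α,19-bis(3-methylbutanoyloxy)-13,14,15,16-tetranorlabda-8,11-dien-6β-ol | CC1=C(C=C)[C@@]2(C)CC[C@@H](OC(=O)CC(C)C)[C@](C)(COC(=O)CC(C)C)[C@@H]2[C@H](O)C1 | intermediate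
24 | 2,2,6-trimethyl-4H-1,3-dioxin-4-one | CC1=CC(=O)OC(C)(C)O1 | starting material
25 | 2-(trimethylsilyl)ethanol | C[Si](C)(C)CCO | starting material
26 | 2-(trimethylsilyl)ethyl 3-oxobutanoate | CC(=O)CC(=O)OCC[Si](C)(C)C | intermediate
27 | 2-(trimethylsilyl)ethyl (2E)-3-{[(trifluoromethyl)sulfonyl]oxy}but-2-enoate | C/C(OS(=O)(=O)C(F)(F)F)=C\C(=O)OCC[Si](C)(C)C | intermediate
28 | C12 alkyl-9-BBN borane of 23 | CC1=C(CCB2C3CCCC2CCC3)[C@@]2(C)CC[C@@H](OC(=O)CC(C)C)[C@](C)(COC(=O)CC(C)C)[C@@H]2[C@H](O)C1 | intermediate (not isolated)
29 | 2-(trimethylsilyl)ethyl (13E)-6β-hydroxy-3α,19-bis(3-methylbutanoyloxy)labda-8,13-dien-15-oate | CC1=C(CC/C(C)=C/C(=O)OCC[Si](C)(C)C)[C@@]2(C)CC[C@@H](OC(=O)CC(C)C)[C@](C)(COC(=O)CC(C)C)[C@@H]2[C@H](O)C1 | intermediate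
30 | (13E)-6β-hydroxy-3α,19-bis(3-methylbutanoyloxy)labda-8,13-dien-15-oic acid (CNP0333611.1) | CC1=C(CC/C(C)=C/C(=O)O)[C@@]2(C)CC[C@@H](OC(=O)CC(C)C)[C@](C)(COC(=O)CC(C)C)[C@@H]2[C@H](O)C1 | target

## Step count and least certain steps

Total step count: 18. Longest linear sequence: 15 steps (steps 1–3, 5–14, 17, 18).

**Step 14 (key step).** The methylidene may add to the hindered alkyne with the opposite regiochemistry. The carbene at C11 would then close in the endo sense to a seven-membered ring or be trapped by ethylene as an open-chain diene. Closure to a tetrasubstituted alkene next to quaternary C10 is slow, so catalyst decay may overtake it. Fallback, from 22 directly to 23 with no new compound: a π-acid-catalysed enyne skeletal rearrangement with PtCl2 in toluene at 80 °C. This goes through a cyclopropyl platinum carbene and not through a metal alkylidene, gives the same 1-vinylcycloalkene connectivity, and is favoured by the cation-stabilising methyl group on C8.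

**Step 5.** The ester-bearing silyloxy diene is only moderately nucleophilic, so conjugate addition without ring closure, loss of the silyl group, or insufficient facial discrimination may occur. Fallback, from 5 and 7, returning at 11: cycloaddition promoted by Et2AlCl (or by heat) gives racemic material, carried through steps 6 and 7. Compounds 8–11 are then accompanied by their mirror images: the enantiomeric cycloadduct F1, the enantiomeric keto aldehyde F2, the enantiomeric alkynyl keto ester F3 and the enantiomeric methylated keto ester F4. Racemic 11 is resolved by preparative chromatography on a chiral stationary phase.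

**Step 8.** The monocyclic ketone can react through the ring-flipped chair, in which the C5 ester is axial and shields the β-face. Substrate bias may then oppose the catalyst and erode the facial selectivity at C3. Fallback, from 11, returning at 23: the C3 ketone is carried into the decalin, where bulky hydrides attack 3-oxo-4,4-disubstituted trans-decalins equatorially. LiBH4 reduces the ketone and the methyl ester of 11 to the C3-epimeric diol F5. One equivalent of 14 acylates the primary hydroxyl to give the monoester F6, and Dess–Martin oxidation gives the keto ester F7. The conditions of steps 11–14 then give the acid F8, the acid chloride F9, the aldehyde F10, the 3-oxo enyne F11 and the 3-oxo diene F12. LiBH(s-Bu)3 at −78 °C gives the 3α-alcohol F13. Acylation with 14 and 4-(dimethylamino)pyridine, which leaves the 6β-hydroxyl with its two syn-axial neighbours free, reaches 23.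

**Step 13.** The aldehyde carbon lies between two quaternary centres, so addition may be slow, and the intrinsic facial preference of the aldehyde may oppose the reagent, which would give a C6 epimer mixture. Fallback, from 18, returning at 22: zinc-mediated Barbier addition of 19 in THF/aq. NH4Cl gives 22 together with its C6 epimer F14. Dess–Martin oxidation of the mixture gives the β,γ-unsaturated ketone F15. Reduction with the (S)-oxazaborolidine of step 8 and catecholborane, with C5 as the large and C7 as the small flank, returns the (6R)-alcohol 22.

## Further compounds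

F0 | step 14 | none | none
F1 | step 5 | enantiomer of cycloadduct 8 | O=C[C@]1(C)CC=C(O[Si](C(C)C)(C(C)C)C(C)C)C(C(=O)OC)[C@H]1C(=O)OC(C)(C)C
F2 | step 5 | enantiomer of keto aldehyde 9 | O=C[C@]1(C)CCC(=O)C(C(=O)OC)[C@H]1C(=O)OC(C)(C)C
F3 | step 5 | enantiomer of alkynyl keto ester 10 | C#C[C@]1(C)CCC(=O)C(C(=O)OC)[C@H]1C(=O)OC(C)(C)C
F4 | step 5 | enantiomer of methylated keto ester 11 | C#C[C@]1(C)CCC(=O)[C@@](C)(C(=O)OC)[C@H]1C(=O)OC(C)(C)C
F5 | step 8 | C3-epimeric 3,19-diol tert-butyl ester | C#C[C@@]1(C)CCC(O)[C@](C)(CO)[C@@H]1C(=O)OC(C)(C)C
F6 | step 8 | 19-isovalerate 3-ol (C3 epimers) | C#C[C@@]1(C)CCC(O)[C@](C)(COC(=O)CC(C)C)[C@@H]1C(=O)OC(C)(C)C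
F7 | step 8 | 3-oxo 19-isovalerate tert-butyl ester | C#C[C@@]1(C)CCC(=O)[C@](C)(COC(=O)CC(C)C)[C@@H]1C(=O)OC(C)(C)C
F8 | step 8 | 3-oxo 19-isovalerate C6 acid | C#C[C@@]1(C)CCC(=O)[C@](C)(COC(=O)CC(C)C)[C@@H]1C(=O)O
F9 | step 8 | 3-oxo 19-isovalerate C6 acid chloride | C#C[C@@]1(C)CCC(=O)[C@](C)(COC(=O)CC(C)C)[C@@H]1C(Cl)=O
F10 | step 8 | 3-oxo 19-isovalerate C6 aldehyde | C#C[C@@]1(C)CCC(=O)[C@](C)(COC(=O)CC(C)C)[C@@H]1C=O
F11 | step 8 | 3-oxo ring A enyne | C#C[C@@]1(C)CCC(=O)[C@](C)(COC(=O)CC(C)C)[C@@H]1[C@H](O)CC(C)=C
F12 | step 8 | 6β-hydroxy-19-(3-methylbutanoyloxy)-13,14,15,16-tetranorlabda-8,11-dien-3-one | CC1=C(C=C)[C@@]2(C)CCC(=O)[C@](C)(COC(=O)CC(C)C)[C@@H]2[C@H](O)C1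
F13 | step 8 | 19-(3-methylbutanoyloxy)-13,14,15,16-tetranorlabda-8,11-diene-3α,6β-diol | CC1=C(C=C)[C@@]2(C)CC[C@@H](O)[C@](C)(COC(=O)CC(C)C)[C@@H]2[C@H](O)C1
F14 | step 13 | C6 epimer of enyne 22 | C#C[C@@]1(C)CC[C@@H](OC(=O)CC(C)C)[C@](C)(COC(=O)CC(C)C)[C@@H]1[C@@H](O)CC(C)=C
F15 | step 13 | C6 ketone of enyne 22 (β,γ-unsaturated) | C#C[C@@]1(C)CC[C@@H](OC(=O)CC(C)C)[C@](C)(COC(=O)CC(C)C)[C@@H]1C(=O)CC(C)=C
A1 | alternative 1 | tricyclic 19,6β-lactone with 3α-silyloxy, 1,2-alkene and 8,9-alkene | CC1=C(CCC2(C)OCCO2)[C@@]3(C)C=C[C@@H](O[Si](C)(C)C(C)(C)C)[C@](C)(C(=O)O4)[C@@H]3[C@H]4C1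
A2 | alternative 2 | 4,4-dimethoxy-2,6-dimethylcyclohexa-2,5-dien-1-one | COC1(OC)C=C(C)C(=O)C(C)=C1
A3 | alternative 2 | trans-fused 3,6,9-trioxo-7-ene decalin with C19 methyl ester on C4 | CC1=CC(=O)[C@H]2C(C(=O)OC)C(=O)CC[C@]2(C)C1=O
A4 | alternative 3 | trans-decalin keto ester with 3-oxo, 19-methyl ester, 6α-silyloxy, 8(17)-alkene and C13 ketal | C=C1[C@H](CCC2(C)OCCO2)[C@@]3(C)CCC(=O)[C@](C)(C(=O)OC)[C@@H]3[C@@H](O[Si](C)(C)C(C)(C)C)C1
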